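**Late loss.** 0.418 /min is the logarithmic loss of intermediate A between 2.00 min and 4.00 min, averaged over the grey and teal runs, which bracket your flask in substrate.

| flask | substrate | reagent | remark | time |
|---|---|---|---|---|
| grey | 0.0067 M | 0.025 M (fed, over 25 s) | run made earlier |  |
| teal | 0.015 M | 0.025 M (fed, over 25 s) | run made earlier |  |
| green | 0.010 M | 0.050 M (fed, over 25 s) | run made earlier |  |
| flask | 0.010 M | 0.0250 M (fed, over 25 s) |  | 4.0 min |

| run | time / min | intermediate A / % | product / % |
|---|---|---|---|
| grey | 0.333 | 4 | 2 |
| grey | 0.667 | 18 | 2 |
| grey | 1.33 | 28 | 5 |
| grey | 2.00 | 24 | 7 |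
| grey | 4.00 | 10 | 17 |
| teal | 0.333 | 7 | 2 |
| teal | 0.667 | 19 | 4 |
| teal | 1.33 | 24 | 3 |
| teal | 2.00 | 20 | 6 |
| teal | 4.00 | 9 | 15 |
| green | 0.333 | 12 | 1 |
| green | 0.667 | 34 | 0 |
| green | 1.33 | 35 | 6 |
| green | 2.00 | 30 | 13 |
| green | 4.00 | 6 | 20 |

(each reading ± 1.5 percentage points)

- time, not beyond 4.0 min, at which the flask holds most intermediate A
- the amount of intermediate A, in percent of the substrate charged, at that time

- the numbers in the tables scatter with a standard deviation of 1.5 percentage points
- a reading or a percentage of product counts all its forms, free or not

**Reagent order.** The green run, with twice the reagent, reads 0.805 /min, twice that loss. So my reckoning takes the late loss as the substrate's fraction left falling at a rate in proportion to the reagent present, a second-order step, first order in each partner.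

**Two slowings.** Reagent arrives evenly, so your flask's clock starts late by half the feed, 0.208 min. Each unit fraction of substrate used also costs 0.400 of the reagent charge. I assume 75.0% of the substrate is used in the late window, which leaves a factor of 0.700. The start rate, meaning the substrate's logarithmic loss per minute with the whole reagent charge present, is therefore 0.598 /min, a half-life of 1.16 min. Averaging the factor from its starting value of 1 gives 0.850, so I expect 14.6% of the substrate left in your flask at 4.0 min.

**The forecast.** It gives 27% (24% to 30%) at 1.3 min (1 min to 1.7 min), judging that “the timing hardly depends on substrate”.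

**The flask.** It holds 25.0% at 1.37 min, inside both ranges.

    substrate + reagent → intermediate A (k = 0.420 /M/s)
    intermediate A → intermediate B (k = 0.0170 /s)
    substrate + reagent → product (k = 0.0240 /M/s)
    intermediate B ⇌ product (K = 0.560, k = 0.00250 /s)
    crystals ⇌ product, rate k5*(cs5 - [product]) while solid is left; crystals form when [product] > cs5 (solubility = 5.80 mM, k = 0.920 /s)

**Half-lives.** In your flask, the half-life of intermediate A by its turning into intermediate B is 0.68 min at 1.14 min, shorter than the substrate's 1.16 min at the start rate. Intermediate A then falls to 10.4% by 4.00 min, with 14.5% of the substrate left. In the neighbour flask with 0.10 M of reagent, the start rate scales to 2.39 /min, a half-life of 0.290 min, shorter than that of intermediate A. That neighbour flask reaches 50.1% of intermediate A and keeps 0.010% of its substrate at 4.00 min.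

The readings were generated by integration with constants of no real substance, and the scatter is random.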